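**Plan**
- Retrosynthesis: ring A'' of the apigenin unit is dismantled in one operation at C5''–C6'', C7''–C8'' and C4a''–C5'' into an α-aryl α-diazo ketone and isopropoxyacetylene. The diazo ketone is cut at the ring B C3'–CH2 bond into a 3'-bromoflavone and a 6-acetyl-2-aryl-4-pyranone, and these at their pyranone C–O and 1,3-dicarbonyl C–C bonds.
- Enabling feature: C8'' is the crowded biaryl carbon between C7''–O and C8a''–O1'', and ring A'' is a 5'',7''-resorcinol. A ketene–ynol ether benzannulation gives this pattern when ring B and the 4-pyranone (future ring C'') already sit on the ketene carbon and the pyranone C5=C6 bond becomes C4a''–C8a''.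
- Forward: ring C of the 6-methylflavone is closed onto ring A with ring B as a bromoanisole; the 4-pyranone carrying ring B''' is built from a triketone; both are joined at C3', the diazo group is installed, and ring A'' is closed last, before one global deprotection.
- Protecting groups: 7''-O arrives as an isopropyl ether (the ynol ether is made reliably from propan-2-ol and is small at the hindered carbon), 4'''-O is benzyl and the chelated 5-O stays methyl. BCl3 cleaves all three while the 7- and 4'-methyl ethers remain.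
- Stereochemistry: nothing to set, since the target has no stereocentre and its 3'–8'' axis carries no descriptor; stereocentres that arise inside the key step are erased there.

Key step: step 10

Remark: locants without primes and with one prime belong to the 6-methylflavone unit (rings A, C and B), those with two and three primes to the apigenin unit (rings A'', C'' and B''').
Remark: the biaryl axis is treated as configurationally undefined, as drawn.

**Route**

Step 1
Reactants: 1 2,6-dimethoxytoluene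
Product: 3 3,5-dimethoxy-4-methylphenol, via aryl pinacol boronate 2 (not isolated)
Conditions: [Ir(OMe)(cod)]2 (1.5 mol%), dtbpy (3 mol%), B2pin2 (0.55 equiv), THF, 80 °C; then KHSO5 (as 2KHSO5·KHSO4·K2SO4), acetone–H2O, rt
Reagents that add atoms: bis(pinacolato)diboron CC1(C)OB(OC1(C)C)B1OC(C)(C)C(C)(C)O1 (boron of 2); potassium peroxymonosulfate [K+].[O-]S(=O)(=O)OO (oxygen of 3)
Why: [Ir(OMe)(cod)]2/dtbpy-catalysed C–H borylation is sterically governed and selects the only C–H bond without an ortho substituent (para to the methyl group), and the boronate is oxidised in the same flask by peroxymonosulfate to the phenol.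

Step 2
Reactants: 3 3,5-dimethoxy-4-methylphenol
Product: 4 1-(6-hydroxy-2,4-dimethoxy-3-methylphenyl)ethanone
Conditions: AcOH, BF3·OEt2 (3 equiv), 90 °C; then H2O
Reagents that add atoms: acetic acid CC(=O)O
Why: BF3-mediated ortho-acylation of the phenol (Friedel–Crafts/Fries type) can only take place at the two equivalent positions next to the hydroxyl group, and the boron chelate of the product is hydrolysed on work-up.

Step 3
Reactants: 4 1-(6-hydroxy-2,4-dimethoxy-3-methylphenyl)ethanone; 5 3-bromo-4-methoxybenzoic acid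
Product: 7 2-acetyl-3,5-dimethoxy-4-methylphenyl 3-bromo-4-methoxybenzoate, via acid chloride 6 (not isolated)
Conditions: 5, (COCl)2, DMF (cat.), CH2Cl2, rt; evaporate; then 4, Et3N, DMAP (cat.), CH2Cl2, 0 °C → rt
Reagents that add atoms: oxalyl chloride O=C(Cl)C(=O)Cl (chlorine of 6)
Why: Acid chloride formation followed by DMAP-catalysed O-acylation of the hydrogen-bonded phenol is routine and provides the aryl ester needed for the Baker–Venkataraman rearrangement.

Step 4
Reactants: 7 2-acetyl-3,5-dimethoxy-4-methylphenyl 3-bromo-4-methoxybenzoate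
Product: 9 3'-bromo-5,7,4'-trimethoxy-6-methylflavone, via 1,3-diketone 8 (not isolated)
Conditions: KOH, pyridine, 50 °C; AcOH; then H2SO4 (cat.), AcOH, 100 °C
Reagents that add atoms: none
Why: Baker–Venkataraman rearrangement moves the aroyl group from oxygen to the acetyl carbon through the ketone enolate, and acid-catalysed cyclodehydration through the only free phenol closes ring C so that the methyl group can only lie at C6.

Step 5
Reactants: 10 4'-(benzyloxy)acetophenone
Product: 11 1-[4-(benzyloxy)phenyl]butane-1,3-dione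
Conditions: NaH, EtOAc, THF, 60 °C; then aq. HCl
Reagents that add atoms: ethyl acetate CCOC(C)=O
Why: Crossed Claisen condensation of the methyl ketone enolate with ethyl acetate is pulled to completion by deprotonation of the 1,3-diketone formed.

Step 6
Reactants: 11 1-[4-(benzyloxy)phenyl]butane-1,3-dione; 12 methyl 2,2-dimethoxypropanoate
Product: 14 6-acetyl-2-[4-(benzyloxy)phenyl]-4H-pyran-4-one, via triketone ketal 13 (not isolated)
Conditions: LiN(i-Pr)2 (3.2 equiv), THF, −78 → 0 °C; 12, −78 °C → rt; aq. HCl; then conc. HCl, EtOH, 60 °C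
Reagents that add atoms: none
Why: The dianion of the 1,3-diketone is acylated at its terminal carbon by the ketal-masked pyruvate ester (classical triketone synthesis), and aqueous acid then cyclodehydrates the 1,3,5-triketone to the 4-pyranone and hydrolyses the ketal to the acetyl group.

Step 7
Reactants: 15 propan-2-ol; 16 trichloroethylene
Product: 19 isopropoxyacetylene, via dichlorovinyl ether 17 (not isolated), via chloroalkynyl ether 18 (not isolated)
Conditions: KH, THF, 0 °C; 16, −50 °C → rt; n-BuLi (2.5 equiv), −78 → −40 °C; H2O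
Reagents that add atoms: none
Why: Addition–elimination of the alkoxide on trichloroethylene gives the 1,2-dichlorovinyl ether, n-BuLi effects dehydrochlorination and chlorine–lithium exchange, and protonation of the lithium acetylide gives the terminal ynol ether (the standard trichloroethylene route to 1-alkoxyalkynes), which is volatile and is kept as a dried, assayed solution.

Step 8
Reactants: 14 6-acetyl-2-[4-(benzyloxy)phenyl]-4H-pyran-4-one; 9 3'-bromo-5,7,4'-trimethoxy-6-methylflavone
Product: 20 2-[4-(benzyloxy)phenyl]-6-{[5-(5,7-dimethoxy-6-methyl-4-oxo-4H-chromen-2-yl)-2-methoxyphenyl]acetyl}-4H-pyran-4-one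
Conditions: 14 (1.3 equiv), Pd2(dba)3 (2.5 mol%), Xantphos (6 mol%), K3PO4, toluene, 90 °C
Reagents that add atoms: none
Why: Pd2(dba)3/Xantphos-catalysed α-arylation of a methyl ketone proceeds by oxidative addition of the aryl bromide to zerovalent palladium, enolate coordination and reductive elimination, and the ortho-methoxy group together with the acidity of the product disfavours a second arylation.

Step 9
Reactants: 20 2-[4-(benzyloxy)phenyl]-6-{[5-(5,7-dimethoxy-6-methyl-4-oxo-4H-chromen-2-yl)-2-methoxyphenyl]acetyl}-4H-pyran-4-one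
Product: 21 2-[4-(benzyloxy)phenyl]-6-{diazo[5-(5,7-dimethoxy-6-methyl-4-oxo-4H-chromen-2-yl)-2-methoxyphenyl]acetyl}-4H-pyran-4-one
Conditions: 4-acetamidobenzenesulfonyl azide, DBU, MeCN, 0 °C → rt, dark
Reagents that add atoms: 4-acetamidobenzenesulfonyl azide CC(=O)Nc1ccc(cc1)S(=O)(=O)N=[N+]=[N-]
Why: Regitz diazo transfer to the methylene group activated by both the ketone and the aryl ring needs only a sulfonyl azide and an amidine base.

Step 10
Reactants: 21 2-[4-(benzyloxy)phenyl]-6-{diazo[5-(5,7-dimethoxy-6-methyl-4-oxo-4H-chromen-2-yl)-2-methoxyphenyl]acetyl}-4H-pyran-4-one; 19 isopropoxyacetylene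
Product: 26 5-O-methyl-7''-O-isopropyl-4'''-O-benzyl taiwanhomoflavone A, via aryl(pyranonyl)ketene 22 (not isolated), via vinylcyclobutenone 23 (not isolated), via dienylketene 24 (not isolated), via cyclohexadienone 25 (not isolated)
Conditions: 19 (3 equiv), blue LEDs (450 nm), degassed ClCH2CH2Cl, rt; excess 19 removed in vacuo; then toluene, 90 °C
Reagents that add atoms: none
Why: Proposed new method: blue-light Wolff rearrangement shifts the pyranonyl group to the carbene carbon and gives ketene 22, whose electron-poor carbonyl carbon is attacked by the CH terminus of the ynol ether, so that [2+2] cycloaddition places the isopropoxy carbon on the fully substituted carbon of cyclobutenone 23; heating opens 23 by four-electron conrotatory cleavage to dienylketene 24, and six-electron disrotatory electrocyclisation onto pyranone C5 followed by enolisation of 25 gives the phenol. The closest known reaction type is the Danheiser benzannulation of α-diazo ketones with alkoxy- and silyloxyalkynes, which has not been shown with a 4-pyranone C5=C6 bond as the vinyl unit or with so hindered a ketene. The one new ring, carbocyclic ring A'', is closed by the six-electron electrocyclisation that forms C4a''–C5'' after the cycloaddition has made C5''–C6'' and C7''–C8''. No stereocentre is created in the product: C4 of 23 and C4a of 25 are transient and racemic. The step needs regiocontrol in the cycloaddition, which the ynol ether polarity provides (H to C6'', oxygen to C7''), and because ring B sits on the ketene carbon it can only end at C8''. It also needs closure onto the pyranone and not onto ring B, which is secured because C4' is blocked by methoxy, closure at C2' would set the new C–O bond peri to the chromonyl group and break benzene aromaticity, and the weakly aromatic pyranone offers C5 next to a carbonyl that hydrogen-bonds the emerging 5''-OH; blue light is absorbed only by the diazo chromophore and spares the flavone and the photolabile 4-pyranone.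

Step 11
Reactants: 26 5-O-methyl-7''-O-isopropyl-4'''-O-benzyl taiwanhomoflavone A
Product: 27 taiwanhomoflavone A
Conditions: BCl3 (10 equiv), C6HMe5, CH2Cl2, −78 °C → rt; then H2O
Reagents that add atoms: none
Why: BCl3 cleaves the benzyl ether (benzyl cation trapped by pentamethylbenzene), the secondary isopropyl ether and, by chelation to the C4 carbonyl, the peri 5-methoxy group only, so that the unchelated 7- and 4'-methyl ethers of the target should survive (Lewis acid ether cleavage).

**Compound list**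
1 | 2,6-dimethoxytoluene | COc1cccc(OC)c1C | starting material
2 | 2-(3,5-dimethoxy-4-methylphenyl)-4,4,5,5-tetramethyl-1,3,2-dioxaborolane | COc1cc(B2OC(C)(C)C(C)(C)O2)cc(OC)c1C | intermediate
3 | 3,5-dimethoxy-4-methylphenol | COc1cc(O)cc(OC)c1C | intermediate
4 | 1-(6-hydroxy-2,4-dimethoxy-3-methylphenyl)ethanone | CC(=O)c1c(O)cc(OC)c(C)c1OC | intermediate
5 | 3-bromo-4-methoxybenzoic acid | COc1ccc(C(=O)O)cc1Br | starting material
6 | 3-bromo-4-methoxybenzoyl chloride | COc1ccc(C(=O)Cl)cc1Br | intermediate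
7 | 2-acetyl-3,5-dimethoxy-4-methylphenyl 3-bromo-4-methoxybenzoate | CC(=O)c1c(OC(=O)c2ccc(OC)c(Br)c2)cc(OC)c(C)c1OC | intermediate
8 | 1-(3-bromo-4-methoxyphenyl)-3-(6-hydroxy-2,4-dimethoxy-3-methylphenyl)propane-1,3-dione | COc1ccc(C(=O)CC(=O)c2c(O)cc(OC)c(C)c2OC)cc1Br | intermediate
9 | 3'-bromo-5,7,4'-trimethoxy-6-methylflavone [2-(3-bromo-4-methoxyphenyl)-5,7-dimethoxy-6-methyl-4H-chromen-4-one] | COc1ccc(-c2cc(=O)c3c(OC)c(C)c(OC)cc3o2)cc1Br | intermediate
10 | 4'-(benzyloxy)acetophenone | CC(=O)c1ccc(OCc2ccccc2)cc1 | starting material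
11 | 1-[4-(benzyloxy)phenyl]butane-1,3-dione | CC(=O)CC(=O)c1ccc(OCc2ccccc2)cc1 | intermediate
12 | methyl 2,2-dimethoxypropanoate | COC(=O)C(C)(OC)OC | starting material
13 | 1-[4-(benzyloxy)phenyl]-6,6-dimethoxyheptane-1,3,5-trione | COC(C)(OC)C(=O)CC(=O)CC(=O)c1ccc(OCc2ccccc2)cc1 | intermediate
14 | 6-acetyl-2-[4-(benzyloxy)phenyl]-4H-pyran-4-one | CC(=O)c1cc(=O)cc(-c2ccc(OCc3ccccc3)cc2)o1 | intermediate
15 | propan-2-ol | CC(C)O | starting material
16 | trichloroethylene | ClC=C(Cl)Cl | starting material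
17 | (E)-1,2-dichloro-1-(propan-2-yloxy)ethene | CC(C)O/C(Cl)=C\Cl | intermediate
18 | 1-chloro-2-(propan-2-yloxy)ethyne | CC(C)OC#CCl | intermediate
19 | isopropoxyacetylene [2-(ethynyloxy)propane] | C#COC(C)C | intermediate
20 | 2-[4-(benzyloxy)phenyl]-6-{[5-(5,7-dimethoxy-6-methyl-4-oxo-4H-chromen-2-yl)-2-methoxyphenyl]acetyl}-4H-pyran-4-one | COc1ccc(-c2cc(=O)c3c(OC)c(C)c(OC)cc3o2)cc1CC(=O)c1cc(=O)cc(-c2ccc(OCc3ccccc3)cc2)o1 | intermediate
21 | 2-[4-(benzyloxy)phenyl]-6-{diazo[5-(5,7-dimethoxy-6-methyl-4-oxo-4H-chromen-2-yl)-2-methoxyphenyl]acetyl}-4H-pyran-4-one | COc1ccc(-c2cc(=O)c3c(OC)c(C)c(OC)cc3o2)cc1C(=[N+]=[N-])C(=O)c1cc(=O)cc(-c2ccc(OCc3ccccc3)cc2)o1 | intermediate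
22 | 2-[4-(benzyloxy)phenyl]-6-{1-[5-(5,7-dimethoxy-6-methyl-4-oxo-4H-chromen-2-yl)-2-methoxyphenyl]-2-oxoethenyl}-4H-pyran-4-one (ketene) | COc1ccc(-c2cc(=O)c3c(OC)c(C)c(OC)cc3o2)cc1C(=C=O)c1cc(=O)cc(-c2ccc(OCc3ccccc3)cc2)o1 | intermediate
23 | 4-[5-(5,7-dimethoxy-6-methyl-4-oxo-4H-chromen-2-yl)-2-methoxyphenyl]-4-{6-[4-(benzyloxy)phenyl]-4-oxo-4H-pyran-2-yl}-3-(propan-2-yloxy)cyclobut-2-en-1-one (racemic) | COc1ccc(-c2cc(=O)c3c(OC)c(C)c(OC)cc3o2)cc1C1(c2cc(=O)cc(-c3ccc(OCc4ccccc4)cc3)o2)C(=O)C=C1OC(C)C | intermediate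
24 | 2-[4-(benzyloxy)phenyl]-6-{1-[5-(5,7-dimethoxy-6-methyl-4-oxo-4H-chromen-2-yl)-2-methoxyphenyl]-4-oxo-2-(propan-2-yloxy)buta-1,3-dienyl}-4H-pyran-4-one (dienylketene, pyranonyl cis to the ketene arm) | COc1ccc(-c2cc(=O)c3c(OC)c(C)c(OC)cc3o2)cc1/C(c1cc(=O)cc(-c2ccc(OCc3ccccc3)cc2)o1)=C(/C=C=O)OC(C)C | intermediate
25 | 8-[5-(5,7-dimethoxy-6-methyl-4-oxo-4H-chromen-2-yl)-2-methoxyphenyl]-2-[4-(benzyloxy)phenyl]-7-(propan-2-yloxy)-4aH-chromene-4,5-dione (racemic keto tautomer) | COc1ccc(-c2cc(=O)c3c(OC)c(C)c(OC)cc3o2)cc1C1=C2OC(c3ccc(OCc4ccccc4)cc3)=CC(=O)C2C(=O)C=C1OC(C)C | intermediate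
26 | 5-O-methyl-7''-O-isopropyl-4'''-O-benzyl taiwanhomoflavone A [8-[5-(5,7-dimethoxy-6-methyl-4-oxo-4H-chromen-2-yl)-2-methoxyphenyl]-2-[4-(benzyloxy)phenyl]-5-hydroxy-7-(propan-2-yloxy)-4H-chromen-4-one] | COc1ccc(-c2cc(=O)c3c(OC)c(C)c(OC)cc3o2)cc1-c1c(OC(C)C)cc(O)c2c(=O)cc(-c3ccc(OCc4ccccc4)cc3)oc12 | intermediate
27 | taiwanhomoflavone A [8-[5-(5-hydroxy-7-methoxy-6-methyl-4-oxo-4H-chromen-2-yl)-2-methoxyphenyl]-5,7-dihydroxy-2-(4-hydroxyphenyl)-4H-chromen-4-one] | COc1ccc(-c2cc(=O)c3c(O)c(C)c(OC)cc3o2)cc1-c1c(O)cc(O)c2c(=O)cc(-c3ccc(O)cc3)oc12 | target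

**Step count**
Total steps: 11. Longest linear sequence: 8 (steps 1, 2, 3, 4, 8, 9, 10, 11).

**Steps most likely to fail**

1. Step 10. What may go wrong:
- carbene reactions (attack of the ortho-methoxy oxygen on the carbene) may outrun the Wolff shift;
- the hindered ketene may fail to add the ynol ether or add it across its C=O bond;
- the six-electron closure may go onto ring B instead of the pyranone.

Fallback (known chemistry, from 9, rejoining at 27): the biaryl bond is made by Suzuki–Miyaura coupling.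
- Bromoflavone 9 is converted by Miyaura borylation (B2pin2, Pd(dppf)Cl2, KOAc, dioxane, 90 °C) into 5,7-dimethoxy-2-[4-methoxy-3-(pinacolboryl)phenyl]-6-methyl-4H-chromen-4-one F1.
- Commercial apigenin (5,7,4'-trihydroxyflavone) is perbenzylated (BnBr, K2CO3, DMF, 80 °C) to 5,7,4'-tri-O-benzylapigenin F2.
- F2 is iodinated at C8, the site expected for 5-O-alkylated 5,7-dioxygenated flavones (N-iodosuccinimide, CF3CO2H cat., MeCN), to 8-iodo-5,7,4'-tri-O-benzylapigenin F3.
- Coupling of F1 with F3 (Pd(OAc)2, SPhos, K3PO4, toluene–H2O, 100 °C) should give the protected biflavone 5-O-methyl-5'',7'',4'''-tri-O-benzyl taiwanhomoflavone A F4.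
- The BCl3/C6HMe5 conditions of step 11 then remove the three benzyl groups and the chelated 5-methyl group to reach 27.

2. Step 8. What may go wrong:
- self-condensation or base-induced ring opening of the acetylpyranone enolate;
- slow coupling at the ortho-methoxy bromide;
- a second arylation.

Fallback (from 14 and 9, rejoining at 21): the aryl–carbon bond is formed on a diazo carbon instead of an enolate.
- Methyl ketone 14 undergoes detrifluoroacetylative diazo transfer. LiN(SiMe3)2 and CF3CO2CH2CF3 in THF at −78 °C give 1-{6-[4-(benzyloxy)phenyl]-4-oxo-4H-pyran-2-yl}-4,4,4-trifluorobutane-1,3-dione F5; MsN3, Et3N and H2O in MeCN then give 2-[4-(benzyloxy)phenyl]-6-(diazoacetyl)-4H-pyran-4-one F6.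
- Bromide 9 is changed into 3'-iodo-5,7,4'-trimethoxy-6-methylflavone F7 by an aromatic Finkelstein reaction (CuI, trans-N,N'-dimethylcyclohexane-1,2-diamine, NaI, dioxane, 110 °C).
- C–H arylation of F6 with F7 (Pd(PPh3)4, Ag2CO3, Et3N, toluene, rt) should lead directly to diazo ketone 21, bypassing ketone 20.

3. Step 6. What may go wrong:
- acylation of the dianion at oxygen or at the central carbon;
- after ketal hydrolysis, closure of the 1,2-diketone terminus to a furanone instead of cyclodehydration to the pyranone.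

Fallback (from 11, rejoining at 14): the pyranone is made first as its ester.
- Diketone 11 is condensed with diethyl oxalate (NaOEt, EtOH) to ethyl 6-[4-(benzyloxy)phenyl]-2,4,6-trioxohexanoate F8.
- F8 closes in ethanolic HCl to ethyl 6-[4-(benzyloxy)phenyl]-4-oxo-4H-pyran-2-carboxylate F9.
- Crossed Claisen condensation with the lithium enolate of tert-butyl acetate (LiN(i-Pr)2, THF, −78 °C) gives tert-butyl 3-{6-[4-(benzyloxy)phenyl]-4-oxo-4H-pyran-2-yl}-3-oxopropanoate F10.
- CF3CO2H in CH2Cl2 followed by warming in toluene removes the tert-butyl group and CO2 and returns to 14.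

**Further compounds**
F1 | step 10 | 5,7-dimethoxy-2-[4-methoxy-3-(4,4,5,5-tetramethyl-1,3,2-dioxaborolan-2-yl)phenyl]-6-methyl-4H-chromen-4-one | COc1ccc(-c2cc(=O)c3c(OC)c(C)c(OC)cc3o2)cc1B1OC(C)(C)C(C)(C)O1
F2 | step 10 | 5,7-bis(benzyloxy)-2-[4-(benzyloxy)phenyl]-4H-chromen-4-one | O=c1cc(-c2ccc(OCc3ccccc3)cc2)oc2cc(OCc3ccccc3)cc(OCc3ccccc3)c12
F3 | step 10 | 5,7-bis(benzyloxy)-2-[4-(benzyloxy)phenyl]-8-iodo-4H-chromen-4-one | O=c1cc(-c2ccc(OCc3ccccc3)cc2)oc2c(I)c(OCc3ccccc3)cc(OCc3ccccc3)c12
F4 | step 10 | 5,7-bis(benzyloxy)-2-[4-(benzyloxy)phenyl]-8-[5-(5,7-dimethoxy-6-methyl-4-oxo-4H-chromen-2-yl)-2-methoxyphenyl]-4H-chromen-4-one | COc1ccc(-c2cc(=O)c3c(OC)c(C)c(OC)cc3o2)cc1-c1c(OCc2ccccc2)cc(OCc2ccccc2)c2c(=O)cc(-c3ccc(OCc4ccccc4)cc3)oc12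
F5 | step 8 | 1-{6-[4-(benzyloxy)phenyl]-4-oxo-4H-pyran-2-yl}-4,4,4-trifluorobutane-1,3-dione | O=C(CC(=O)C(F)(F)F)c1cc(=O)cc(-c2ccc(OCc3ccccc3)cc2)o1
F6 | step 8 | 2-[4-(benzyloxy)phenyl]-6-(diazoacetyl)-4H-pyran-4-one | [N-]=[N+]=CC(=O)c1cc(=O)cc(-c2ccc(OCc3ccccc3)cc2)o1
F7 | step 8 | 2-(3-iodo-4-methoxyphenyl)-5,7-dimethoxy-6-methyl-4H-chromen-4-one | COc1ccc(-c2cc(=O)c3c(OC)c(C)c(OC)cc3o2)cc1I
F8 | step 6 | ethyl 6-[4-(benzyloxy)phenyl]-2,4,6-trioxohexanoate | CCOC(=O)C(=O)CC(=O)CC(=O)c1ccc(OCc2ccccc2)cc1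
F9 | step 6 | ethyl 6-[4-(benzyloxy)phenyl]-4-oxo-4H-pyran-2-carboxylate | CCOC(=O)c1cc(=O)cc(-c2ccc(OCc3ccccc3)cc2)o1
F10 | step 6 | tert-butyl 3-{6-[4-(benzyloxy)phenyl]-4-oxo-4H-pyran-2-yl}-3-oxopropanoate | CC(C)(C)OC(=O)CC(=O)c1cc(=O)cc(-c2ccc(OCc3ccccc3)cc2)o1
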